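Ring A, the six-membered carbocycle, is numbered from the quaternary carbon C1 via the ketone C2, the chain-bearing C3, the ether carbon C4 and the acylated C5 to the enol carbon C6; ring B is the pyranone. Everything rests on cutting C1–C2 and C5–C6. The feature used: C1 looks like Cα of an enal once its prenyl CH2 is read as a former CHO, and the 1,3,5-oxygen pattern at C2, C4, C6 matches a ketene acetal carbon, a silyl enol ether carbon and a C–Si carbon. One catalytic asymmetric Diels–Alder reaction closes ring A, fixes C1 and leaves three unlike oxygen masks. Precursor: pinene-derived (Z)-β-silyl enal 8, partner diene 12.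

Key step: step 8

Remark 1: the sense of induction of the chiral catalysts in steps 8 and 19 on these new substrates is not assigned in advance. A test run shows which of the two equally available antipodes of each catalyst is to be used.
Remark 2: CBM stands for the cis-[(1R,3S)-2,2-dimethyl-3-(prop-1-en-2-yl)cyclobutyl]methyl arm, and enolisable compounds are drawn in one tautomeric form.

Step 1
Reactants: 1 (−)-α-pinene
Product: 2 cis-pinonic acid = 2-[(1R,3R)-3-acetyl-2,2-dimethylcyclobutyl]acetic acid
Conditions: RuCl3·xH2O (2 mol %), NaIO4 (4 equiv), EtOAc–MeCN–H2O, 0 → 23 °C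
Reagents that add atoms: sodium periodate [Na+].[O-]I(=O)(=O)=O
Why: Oxidative cleavage of the trisubstituted alkene by RuO4 generated in situ gives the methyl ketone and the carboxylic acid, and the two ring stereocentres, former bridgeheads, are not touched and therefore stay cis.

Step 2
Reactants: 2 cis-pinonic acid
Product: 3 methyl cis-pinonate (1R,3R)
Conditions: MeI, KHCO3, DMF, 23 °C
Reagents that add atoms: iodomethane CI
Why: SN2 O-alkylation of the carboxylate under a weak base gives the ester without enolising the acetyl-bearing stereocentre.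

Step 3
Reactants: 3 methyl cis-pinonate
Product: 4 methyl 2-[(1R,3S)-2,2-dimethyl-3-(prop-1-en-2-yl)cyclobutyl]acetate (cis)
Conditions: Zn, CH2Br2, TiCl4, THF, −40 → 5 °C (reagent aged); then 3, CH2Cl2, 23 °C
Reagents that add atoms: dibromomethane BrCBr
Why: The Lombardo methylenation uses a non-basic CH2(ZnBr)2–TiCl4 reagent that converts ketones but not esters, so the α-stereocentre is not epimerised and the cis ring is kept.

Step 4
Reactants: 4 methylenated ester
Product: 6 (1S,3R)-2,2-dimethyl-1-(prop-1-en-2-yl)-3-(prop-2-yn-1-yl)cyclobutane (cis), via aldehyde 5 (not isolated)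
Conditions: iBu2AlH (1.1 equiv), CH2Cl2, −78 °C; MeOH; then K2CO3, dimethyl (1-diazo-2-oxopropyl)phosphonate, −78 → 23 °C
Reagents that add atoms: Ohira–Bestmann reagent COP(=O)(OC)C(=[N+]=[N-])C(C)=O
Why: Partial ester reduction to the aluminium hemiacetal followed in the same flask by Ohira–Bestmann (Seyferth–Gilbert) homologation of the released aldehyde is an established ester-to-terminal-alkyne sequence, and the former carboxyl carbon becomes the internal alkyne carbon, the later C1.

Step 5
Reactants: 6 terminal alkyne; 7 benzyl(dimethyl)silane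
Product: 8 (Z)-3-[benzyl(dimethyl)silyl]-2-(CBM)prop-2-enal
Conditions: Rh(acac)(CO)2 (1 mol %), CO (10 atm), toluene, 25 °C
Reagents that add atoms: carbon monoxide [C-]#[O+]
Why: Rhodium-catalysed silylformylation adds silicon to the terminal and CHO to the internal alkyne carbon in a syn manner, which gives the Z-enal and leaves the 1,1-disubstituted alkene alone; silicon carries benzyl because this group is later removed by fluoride, whereas an aryl group would need acid, halogen or peracid that the two alkenes and the cyclobutylcarbinyl system would not survive.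

Step 6
Reactants: 9 1,1-dimethoxyethene; 10 acetyl chloride
Product: 11 4,4-dimethoxybut-3-en-2-one
Conditions: pyridine, CH2Cl2, 0 → 23 °C
Reagents that add atoms: none
Why: C-acylation of the nucleophilic ketene acetal by the acyl chloride and loss of HCl to pyridine gives the push–pull acylketene acetal.

Step 7
Reactants: 11 4,4-dimethoxybut-3-en-2-one
Product: 12 1,1-dimethoxy-3-(trimethylsilyloxy)buta-1,3-diene
Conditions: Me3SiCl, Et3N, ZnCl2 (cat.), toluene, 40 °C
Reagents that add atoms: chlorotrimethylsilane C[Si](C)(C)Cl
Why: Amine/ZnCl2-mediated O-silylation of the methyl ketone is the standard entry to 2-silyloxybutadienes, and the two identical methoxy groups ensure that the elimination after the cycloaddition can only leave OMe on C2, which a mixed methyl silyl ketene acetal (preferential loss of methanol and then of silicon) would not.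

Step 8
Reactants: 8 (Z)-β-silyl enal; 12 diene
Product: 14 (4S,5S)-5-[benzyl(dimethyl)silyl]-4-(CBM)-4-formyl-3-methoxycyclohex-2-en-1-one [ring A: C1 with CHO + CBM; C2–OMe; C4 ketone; C6–Si cis to CHO], via ketal cycloadduct 13 (not isolated)
Conditions: [Co(salen)]SbF6 (5 mol %; the antipode that gives (4S,5S)-14; trivalent cobalt; salen = trans-N,N'-bis(3,5-di-tert-butylsalicylidene)cyclohexane-1,2-diamine dianion), 4 Å MS, CH2Cl2, −40 → 0 °C; then 0.1 M HCl, THF, 0 °C
Reagents that add atoms: none
Why: Proposed new method: the cationic cobalt centre binds the formyl oxygen of s-trans 8, and the CH2 terminus of 12 (largest HOMO coefficient) bonds to the silicon-bearing Cβ (C5–C6) slightly ahead of the bond from the ketene acetal carbon to Cα (C1–C2), in a one-step but asynchronous cycloaddition that is suprafacial on both partners. The closest known reaction type is the chiral-Lewis-acid Diels–Alder reaction of 2-alkylacroleins with 1-amino- or 1-alkoxy-3-silyloxybutadienes, which gives 4-alkyl-4-formylcyclohexenones; not yet shown are a β-silyl substituent on the enal and a 1,1-dialkoxy diene terminus. Ring A closes in the [4π+2π] mode, which in the stepwise limit is a Mukaiyama–Michael addition followed by 6-(enolexo)-exo-trig capture of the dimethoxycarbenium ion by the cobalt enolate. C1 is controlled by the salen ligand, which has to leave open the Si face of Cα (priorities Cβ > CHO > CH2), and C6 by the Z geometry of 8, since suprafacial addition places silicon cis to formyl; the ketal carbon C2 bears two equal groups, so endo or exo approach is of no consequence. The step needs C=C over C=O chemoselectivity, head-to-tail regiochemistry and face selectivity: the fully substituted Cα next to the bound formyl group hinders attack at the carbonyl carbon, the donor–acceptor polarity of the partners fixes the orientation, and Cα carries one alkyl arm only, so its two faces differ clearly for the catalyst. Dilute acid then cleaves the silyl enol ether of 13 and expels one of the two methoxy groups, which can only give the C2 methyl enol ether and C4 ketone of 14.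

Step 9
Reactants: 14 formyl enone
Product: 16 homologated aldehyde [14 with CH2CHO on C1 in place of CHO], via alkenyl boronate 15 (not isolated)
Conditions: CH2(Bpin)2, lithium 2,2,6,6-tetramethylpiperidide, THF, 0 °C; 14, −78 → 23 °C; then NaBO3·4H2O, THF–H2O, 23 °C
Reagents that add atoms: bis(pinacolatoboryl)methane CC1(C)OB(CB2OC(C)(C)C(C)(C)O2)OC1(C)C; sodium perborate [Na+].[O-]OB=O
Why: Boron–Wittig olefination of the non-enolisable aldehyde and oxidation of the alkenyl boronate to the enol and hence the aldehyde is a one-carbon homologation that needs no acid, so the C2 methyl enol ether, the isopropenyl group and the C–Si bond survive and C1 is not touched.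

Step 10
Reactants: 16 homologated aldehyde
Product: 17 prenyl enone [C1 with CH2CH=CMe2 + CBM; C2–OMe; C4 ketone; C6–SiMe2Bn]
Conditions: iPrPPh3I, n-BuLi, THF, 0 °C; 16, −78 → 0 °C
Reagents that add atoms: isopropyltriphenylphosphonium iodide CC(C)[P+](c1ccccc1)(c1ccccc1)c1ccccc1.[I-]
Why: Wittig olefination with the non-stabilised isopropylidene ylide is much faster at the aldehyde than at the vinylogous ester carbonyl and completes the prenyl group, whose CH2 is the former formyl carbon.

Step 11
Reactants: 18 methyl (R)-3-hydroxybutanoate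
Product: 19 methyl (2R,3R)-3-hydroxy-2-methylbutanoate (anti)
Conditions: LiN(iPr)2 (2.2 equiv), THF, −78 → −20 °C; MeI, −78 → 0 °C
Reagents that add atoms: iodomethane CI
Why: In the Fráter–Seebach alkylation the chelated lithium alkoxide enolate is methylated on the face away from the C3 methyl group, so the existing carbinol centre sets the new centre anti, (2R,3R).

Step 12
Reactants: 19 anti hydroxy ester
Product: 20 methyl (2R,3R)-2-methyl-3-(triethylsilyloxy)butanoate
Conditions: Et3SiCl, imidazole, CH2Cl2, 0 °C
Reagents that add atoms: chlorotriethylsilane CC[Si](Cl)(CC)CC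
Why: Imidazole-promoted O-silylation gives a triethylsilyl ether that stands hydride, enolate and periodinane conditions yet falls off in dilute acid.

Step 13
Reactants: 20 silyl ether ester
Product: 21 (2R,3R)-2-methyl-3-(triethylsilyloxy)butanal
Conditions: iBu2AlH, CH2Cl2, −78 °C; aq KNaC4H4O6
Reagents that add atoms: none
Why: Low-temperature iBu2AlH reduction stops at the tetrahedral aluminium hemiacetal, which releases the aldehyde on work-up, and slight epimerisation at C2 would be harmless because this centre later sits next to the ring B ketone, where trans is the stable arrangement.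

Step 14
Reactants: 17 prenyl enone; 21 aldehyde
Product: 22 C5 aldol adduct (mixture at C5 and at the new carbinol carbon)
Conditions: LiN(iPr)2, THF, −78 °C; 21, −78 °C
Reagents that add atoms: none
Why: Kinetic deprotonation of a 3-alkoxyenone occurs at the α' carbon, here C5 as the only enolisable position, and a lithium aldol addition follows; the two new centres are erased in steps 15 and 16, and silicon at C6, unlike oxygen, cannot leave by β-elimination from the enolate.

Step 15
Reactants: 22 aldol adduct
Product: 23 β-diketone [C5 bears C(=O)–(R)-CHMe–(R)-CHMe–OSiEt3]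
Conditions: Dess–Martin periodinane, NaHCO3, CH2Cl2, 0 → 23 °C
Reagents that add atoms: none
Why: Buffered Dess–Martin oxidation turns the β-hydroxy ketone into the β-diketone and leaves alkenes, the tetraorganosilane and the silyl ether untouched.

Step 16
Reactants: 23 β-diketone
Product: 26 ring A/B silane [ring B = (2R,3R)-2,3-dimethyl-2,3-dihydropyran-4-one fused at C4–C5; C2 ketone; C3H2; C6–SiMe2Bn], via hydroxy diketone 24 (not isolated), via methyl dienol ether 25 (not isolated)
Conditions: 1 M HCl, THF, 0 → 23 °C
Reagents that add atoms: water O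
Why: Dilute acid removes the triethylsilyl group, the freed hydroxyl adds to the only carbonyl within reach (C4) and water is lost (cyclodehydration of a δ-hydroxy-β-diketone to a 2,3-dihydropyran-4-one, no bond to either methyl-bearing centre being broken), and the C2 methyl ether, by now a dienol ether, is hydrolysed as well, so that every order of events converges on 26.

Step 17
Reactants: 26 ring A/B silane
Product: 28 C6 carbinol [26 with OH in place of SiMe2Bn; retention], via silanol 27 (not isolated)
Conditions: Bu4NF, THF, 0 °C; then 30 % H2O2, KHCO3, MeOH, 23–40 °C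
Reagents that add atoms: hydrogen peroxide OO; water O
Why: In this Tamao–Fleming oxidation fluoride removes the benzyl group from silicon as toluene and basic peroxide shifts C6 from silicon to oxygen with retention, under nucleophilic conditions that spare both alkenes, while C5 carries no hydrogen and water therefore cannot be eliminated.

Step 18
Reactants: 28 C6 carbinol
Product: 29 ring A/B core [target without the C3 chain; C6 enol hydrogen-bonded to the ring B carbonyl]
Conditions: Dess–Martin periodinane (1.1 equiv), NaHCO3, CH2Cl2, 0 °C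
Reagents that add atoms: none
Why: Dess–Martin oxidation of the allylic C6 carbinol gives the ketone, which tautomerises to the chelated enol, and limiting the oxidant avoids further oxidation at C3.

Step 19
Reactants: 29 ring A/B core; 30 3-phenylprop-2-ynal
Product: 31 enol lactone [(S)-4-phenyl-3,4-dihydropyran-2-one fused at C2(O)–C3]
Conditions: 30 (1.5 equiv), N-mesityl cis-aminoindanol-derived triazolium chloride (10 mol %; antipode chosen for the (S) benzylic centre of 31), iPr2NEt (10 mol %), toluene, 40 °C
Reagents that add atoms: none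
Why: In this N-heterocyclic carbene annulation of stable cyclic enols the ynal is converted by internal redox into an α,β-unsaturated acyl azolium, C3 adds to its β-carbon (Michael or Coates–Claisen pathway) on the face left open by the chiral carbene, which sets the (S) benzylic centre, and only the C2 oxygen can lactonise because the C4 oxygen is tied up in ring B.

Step 20
Reactants: 31 enol lactone
Product: 32 CNP0103716.3 (target)
Conditions: LiOH, THF–H2O, 0 °C; then 1 M HCl to pH 3
Reagents that add atoms: lithium hydroxide [Li+].[OH-]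
Why: Saponification of the activated enol lactone is fast at 0 °C, frees the acid chain and the C2 carbonyl, and touches no stereocentre because ring A is a delocalised anion during the reaction.

Compound list
1 | (−)-α-pinene, (1S,5S) | CC1=CC[C@H]2C[C@@H]1C2(C)C | starting material
2 | cis-pinonic acid, (1R,3R) | CC(=O)[C@@H]1C[C@H](CC(=O)O)C1(C)C | intermediate
3 | methyl cis-pinonate | CC(=O)[C@@H]1C[C@H](CC(=O)OC)C1(C)C | intermediate
4 | methyl 2-[(1R,3S)-2,2-dimethyl-3-(prop-1-en-2-yl)cyclobutyl]acetate | C=C(C)[C@@H]1C[C@H](CC(=O)OC)C1(C)C | intermediate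
5 | 2-[(1R,3S)-2,2-dimethyl-3-(prop-1-en-2-yl)cyclobutyl]acetaldehyde (not isolated) | C=C(C)[C@@H]1C[C@H](CC=O)C1(C)C | intermediate
6 | (1S,3R)-2,2-dimethyl-1-(prop-1-en-2-yl)-3-(prop-2-yn-1-yl)cyclobutane | C=C(C)[C@@H]1C[C@H](CC#C)C1(C)C | intermediate
7 | benzyl(dimethyl)silane | C[SiH](C)Cc1ccccc1 | starting material
8 | (Z)-3-[benzyl(dimethyl)silyl]-2-(CBM)prop-2-enal | C=C(C)[C@@H]1C[C@H](C/C(C=O)=C/[Si](C)(C)Cc2ccccc2)C1(C)C | intermediate
9 | 1,1-dimethoxyethene | C=C(OC)OC | starting material
10 | acetyl chloride | CC(=O)Cl | starting material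
11 | 4,4-dimethoxybut-3-en-2-one | CC(=O)C=C(OC)OC | intermediate
12 | 1,1-dimethoxy-3-(trimethylsilyloxy)buta-1,3-diene | C=C(O[Si](C)(C)C)C=C(OC)OC | intermediate
13 | primary cycloadduct, C2 dimethyl ketal, C3=C4 silyl enol ether (not isolated) | C=C(C)[C@@H]1C[C@H](C[C@@]2(C=O)C(OC)(OC)C=C(O[Si](C)(C)C)C[C@@H]2[Si](C)(C)Cc3ccccc3)C1(C)C | intermediate
14 | (4S,5S)-5-[benzyl(dimethyl)silyl]-4-(CBM)-4-formyl-3-methoxycyclohex-2-en-1-one | C=C(C)[C@@H]1C[C@H](C[C@@]2(C=O)C(OC)=CC(=O)C[C@@H]2[Si](C)(C)Cc3ccccc3)C1(C)C | intermediate
15 | (E)-alkenyl pinacol boronate on C1 (not isolated) | C=C(C)[C@@H]1C[C@H](C[C@@]2(/C=C/B3OC(C)(C)C(C)(C)O3)C(OC)=CC(=O)C[C@@H]2[Si](C)(C)Cc3ccccc3)C1(C)C | intermediate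
16 | homologated aldehyde, CH2CHO on C1 | C=C(C)[C@@H]1C[C@H](C[C@@]2(CC=O)C(OC)=CC(=O)C[C@@H]2[Si](C)(C)Cc3ccccc3)C1(C)C | intermediate
17 | prenyl enone | C=C(C)[C@@H]1C[C@H](C[C@@]2(CC=C(C)C)C(OC)=CC(=O)C[C@@H]2[Si](C)(C)Cc3ccccc3)C1(C)C | intermediate
18 | methyl (R)-3-hydroxybutanoate | C[C@@H](O)CC(=O)OC | starting material
19 | methyl (2R,3R)-3-hydroxy-2-methylbutanoate | O[C@H](C)[C@@H](C)C(=O)OC | intermediate
20 | methyl (2R,3R)-2-methyl-3-(triethylsilyloxy)butanoate | CC[Si](CC)(CC)O[C@H](C)[C@@H](C)C(=O)OC | intermediate
21 | (2R,3R)-2-methyl-3-(triethylsilyloxy)butanal | CC[Si](CC)(CC)O[C@H](C)[C@@H](C)C=O | intermediate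
22 | C5 aldol adduct (mixture at C5 and carbinol carbon) | C=C(C)[C@@H]1C[C@H](C[C@@]2(CC=C(C)C)C(OC)=CC(=O)C(C(O)[C@H](C)[C@@H](C)O[Si](CC)(CC)CC)[C@@H]2[Si](C)(C)Cc3ccccc3)C1(C)C | intermediate
23 | β-diketone (keto form drawn) | C=C(C)[C@@H]1C[C@H](C[C@@]2(CC=C(C)C)C(OC)=CC(=O)C(C(=O)[C@H](C)[C@@H](C)O[Si](CC)(CC)CC)[C@@H]2[Si](C)(C)Cc3ccccc3)C1(C)C | intermediate
24 | δ-hydroxy β-diketone (not isolated) | C=C(C)[C@@H]1C[C@H](C[C@@]2(CC=C(C)C)C(OC)=CC(=O)C(C(=O)[C@H](C)[C@@H](C)O)[C@@H]2[Si](C)(C)Cc3ccccc3)C1(C)C | intermediate
25 | ring B closed, C2 methyl dienol ether (not isolated) | C=C(C)[C@@H]1C[C@H](C[C@@]2(CC=C(C)C)C(OC)=CC3=C(C(=O)[C@H](C)[C@@H](C)O3)[C@@H]2[Si](C)(C)Cc4ccccc4)C1(C)C | intermediate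
26 | ring A/B silane, C2 ketone | C=C(C)[C@@H]1C[C@H](C[C@@]2(CC=C(C)C)C(=O)CC3=C(C(=O)[C@H](C)[C@@H](C)O3)[C@@H]2[Si](C)(C)Cc4ccccc4)C1(C)C | intermediate
27 | dimethylsilanol at C6 (not isolated) | C=C(C)[C@@H]1C[C@H](C[C@@]2(CC=C(C)C)C(=O)CC3=C(C(=O)[C@H](C)[C@@H](C)O3)[C@@H]2[Si](C)(C)O)C1(C)C | intermediate
28 | C6 carbinol | C=C(C)[C@@H]1C[C@H](C[C@@]2(CC=C(C)C)C(=O)CC3=C(C(=O)[C@H](C)[C@@H](C)O3)[C@@H]2O)C1(C)C | intermediate
29 | ring A/B core, C3–H | C=C(C)[C@@H]1C[C@H](C[C@@]2(CC=C(C)C)C(=O)C=C3O[C@H](C)[C@@H](C)C(=O)C3=C2O)C1(C)C | intermediate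
30 | 3-phenylprop-2-ynal | O=CC#Cc1ccccc1 | starting material
31 | enol lactone, (S) at the benzylic carbon | C=C(C)[C@@H]1C[C@H](C[C@@]2(CC=C(C)C)C3=C([C@H](c4ccccc4)CC(=O)O3)C5=C(C(=O)[C@H](C)[C@@H](C)O5)C2=O)C1(C)C | intermediate
32 | CNP0103716.3 | C=C(C)[C@@H]1C[C@H](C[C@@]2(CC=C(C)C)C(=O)C([C@@H](CC(=O)O)c3ccccc3)=C3O[C@H](C)[C@@H](C)C(=O)C3=C2O)C1(C)C | target

Total step count: 20. Longest linear sequence: 15 steps (1–5, 8–10, 14–20) from (−)-α-pinene.

Steps most likely to fail

Step 8. Three things may go wrong:
- The bound enal may be attacked at the formyl carbon (vinylogous aldol or hetero-Diels–Alder channel).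
- The crowded Cα/Cβ pair may react so slowly that the diene decays.
- Face selectivity may be poor.

The fallback gives up catalyst control. Compounds 8 and 12 are heated without any additive (toluene, sealed tube, about 100 °C). This is the classical thermal mode of this diene with enals and enones, in which addition to C=C is the normal course. It should give 13 together with the diastereomeric primary adduct F1. The same dilute-acid treatment then gives 14 and the C1,C6-diastereomeric enone F2. The two enones differ in their relation to the cyclobutane centres and are separated by chromatography. The fallback sets out from 8 and 12 and comes back to the route at 14.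

Step 19. Bond formation at the flanked C3 may be slow, reversible O-acylation may dominate, or the chiral substrate may work against the catalyst and erode facial selectivity. The fallback replaces catalyst control by a much stronger acceptor and a separation. Core 29 is treated with 5-benzylidene-2,2-dimethyl-1,3-dioxane-4,6-dione and catalytic Et3N in MeCN at 60 °C. This is the known Michael addition–lactonisation of cyclic 1,3-dicarbonyl compounds with arylidene Meldrum's acids. The Michael adduct F3 is attacked by the C2 oxygen and loses acetone and carbon dioxide. The result is 31 and the benzylic epimer of the lactone F4, which are diastereomers and are separated. The fallback sets out from 29 and comes back at 31.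

Step 17. Once C6 carries a hydroxyl group next to C1 and the free C2 ketone, base may open ring A by a retro-aldol process. Fluoride may also cleave the allylic C6–Si bond instead of the benzyl–Si bond. The fallback keeps C2 masked during the oxidation:
- Diketone 23 is treated with catalytic camphorsulfonic acid and HC(OMe)3 in MeOH at 23 °C. These water-free conditions pass through 24 and stop at 25, which is now isolated.
- Bu4NF converts 25 into the silanol F5, and H2O2/KHCO3 in MeOH gives the C6 carbinol F6, which has no carbonyl at C2 and so cannot undergo the retro-aldol process.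
- Buffered Dess–Martin oxidation gives the dienone methyl ether F7.
- SN2 demethylation with LiCl in DMSO at about 100 °C, kept short because of possible sigmatropic shifts of the prenyl group, gives 29.

The fallback sets out from 23 and comes back at 29.

Further compounds
F1 | step 8 | C1,C6-diastereomer of cycloadduct 13 | C=C(C)[C@@H]1C[C@H](C[C@]2(C=O)C(OC)(OC)C=C(O[Si](C)(C)C)C[C@H]2[Si](C)(C)Cc3ccccc3)C1(C)C
F2 | step 8 | C1,C6-diastereomer of enone 14 | C=C(C)[C@@H]1C[C@H](C[C@]2(C=O)C(OC)=CC(=O)C[C@H]2[Si](C)(C)Cc3ccccc3)C1(C)C
F3 | step 19 | Michael adduct of 29 with benzylidene Meldrum's acid (both benzylic epimers) | C=C(C)[C@@H]1C[C@H](C[C@@]2(CC=C(C)C)C(=O)C(C(c4ccccc4)C5C(=O)OC(C)(C)OC5=O)=C3O[C@H](C)[C@@H](C)C(=O)C3=C2O)C1(C)C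
F4 | step 19 | benzylic (R) epimer of lactone 31 | C=C(C)[C@@H]1C[C@H](C[C@@]2(CC=C(C)C)C3=C([C@@H](c4ccccc4)CC(=O)O3)C5=C(C(=O)[C@H](C)[C@@H](C)O5)C2=O)C1(C)C
F5 | step 17 | C6 dimethylsilanol with C2 methyl dienol ether | C=C(C)[C@@H]1C[C@H](C[C@@]2(CC=C(C)C)C(OC)=CC3=C(C(=O)[C@H](C)[C@@H](C)O3)[C@@H]2[Si](C)(C)O)C1(C)C
F6 | step 17 | C6 carbinol with C2 methyl dienol ether | C=C(C)[C@@H]1C[C@H](C[C@@]2(CC=C(C)C)C(OC)=CC3=C(C(=O)[C@H](C)[C@@H](C)O3)[C@@H]2O)C1(C)C
F7 | step 17 | C6 dienone, C2 methyl ether | C=C(C)[C@@H]1C[C@H](C[C@@]2(CC=C(C)C)C(OC)=CC3=C(C(=O)[C@H](C)[C@@H](C)O3)C2=O)C1(C)C
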